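## Retrosynthetic overview
1. Target ⇒ Negishi methylation of the C7-C8 enol triflate ⇒ 8-oxo-17-norlabdane diacetate. C9 is set by α-face hydrogenation and is also the equatorial epimer.
2. Ring B (formed last) ⇒ iodonium-triggered alkynyl semipinacol ring expansion. C10 shifts from C8 to C9 of a 1-alkynyl-trans-hydrindan-1-ol, which turns the five-membered ring into ring B and fixes the side chain on C9.
3. C8-C9 bond ⇒ acetylide addition of (S)-3-methylhex-5-yn-1-ol to the hydrindanone. C13 comes from CuH reduction of an unsaturated δ-lactone and C9 from an Ohira-Bestmann homologation.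
4. Ring A (formed second) ⇒ Fe-H (MHAT) radical closure of C4 onto the C3 aldehyde, which creates the gem-dimethyl group, the C3-C4 bond and the 3β-OH together.
5. Five-membered ring (bought) ⇒ 2-methylcyclopentenone + isopropenyl-MgBr + allyl bromide, which sets C5 and C10. Ring order: cyclopentane, then A, then B by expansion.

Assumption: positions carry labdane numbering, and the ligand hands quoted are those expected to give the drawn enantiomers (both antipodes are commercial).

## Route

Step 1
Reactants: 1 2-methylcyclopent-2-en-1-one; 2 isopropenylmagnesium bromide; 3 allyl bromide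
Product: 5 (2S,3S)-2-allyl-2-methyl-3-(prop-1-en-2-yl)cyclopentan-1-one, via bromomagnesium enolate 4 (not isolated)
Conditions: CuBr·SMe2 (5 mol %), (R,S)-Rev-Josiphos (6 mol %), MTBE, -78 °C; then 3, DMPU, -78 °C to rt
Reagents that add atoms: none
Why: In this tandem copper-catalysed asymmetric conjugate addition and enolate alkylation (established on this enone for alkyl Grignards), the ligand controls the face of isopropenyl delivery and so sets C5, and the magnesium enolate is then allylated anti to that group, which fixes the quaternary C10 with methyl and H-5 trans.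

Step 2
Reactants: 5 (2S,3S)-2-allyl-2-methyl-3-(prop-1-en-2-yl)cyclopentan-1-one
Product: 6 3-[(1S,5S)-1-methyl-2-oxo-5-(prop-1-en-2-yl)cyclopentyl]propanal
Conditions: PdCl2(PhCN)2 (10 mol %), CuCl2·2H2O (10 mol %), AgNO2 (5 mol %), t-BuOH/MeNO2 15:1, O2 (1 atm), rt
Reagents that add atoms: dioxygen (O=O)
Why: The nitrite-modified, aldehyde-selective (anti-Markovnikov) Wacker oxidation works best on terminal alkenes next to a quaternary carbon, it leaves the 1,1-disubstituted isopropenyl group and the ketone alone, and the trans arrangement blocks Pd-mediated diene cyclisation, so no stereocentre is touched.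

Step 3
Reactants: 6 3-[(1S,5S)-1-methyl-2-oxo-5-(prop-1-en-2-yl)cyclopentyl]propanal
Product: 7 (3aS,5S,7aS)-5-hydroxy-4,4,7a-trimethyloctahydro-1H-inden-1-one
Conditions: Fe(acac)3 (30 mol %), PhSiH3 (2.5 equiv), EtOH, 60 °C, Ar
Reagents that add atoms: none
Why: In this HAT-initiated reductive radical carbonyl cyclisation, Fe-H transfers a hydrogen atom to the isopropenyl CH2, and the tertiary C4 radical closes 6-exo on the aldehyde through a chair with the oxygen pseudo-equatorial, so ring A, the gem-dimethyl group and the equatorial 3β-OH form together, while attack on the ring ketone would need a four-membered ring.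

Step 4
Reactants: 8 4-methyl-5,6-dihydro-2H-pyran-2-one
Product: 9 (R)-4-methyltetrahydro-2H-pyran-2-one
Conditions: Cu(OAc)2·H2O (2 mol %), (R)-DTBM-SEGPHOS (2 mol %), (EtO)2MeSiH, t-BuOH, toluene, 0 °C
Reagents that add atoms: none
Why: Ligated CuH asymmetric conjugate reduction of a β,β-disubstituted unsaturated lactone delivers hydride to one face of the ring alkene and so sets C13.

Step 5
Reactants: 9 (R)-4-methyltetrahydro-2H-pyran-2-one
Product: 11 (S)-3-methylhex-5-yn-1-ol, via lactol 10 (not isolated)
Conditions: DIBAL-H, CH2Cl2, -78 °C; then MeOH, K2CO3, Ohira-Bestmann reagent, rt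
Reagents that add atoms: dimethyl (1-diazo-2-oxopropyl)phosphonate, CC(=O)C(=[N+]=[N-])P(=O)(OC)OC
Why: Half-reduction gives the lactol, whose open hydroxy-aldehyde form undergoes Ohira-Bestmann (Seyferth-Gilbert) homologation to the terminal alkyne, which adds C9 without touching C13.

Step 6
Reactants: 7 (3aS,5S,7aS)-5-hydroxy-4,4,7a-trimethyloctahydro-1H-inden-1-one; 11 (S)-3-methylhex-5-yn-1-ol
Product: 13 (1S,3aS,5S,7aS)-1-[(4S)-6-hydroxy-4-methylhex-1-yn-1-yl]-4,4,7a-trimethyloctahydro-1H-indene-1,5-diol, via dilithiated alkynol 12 (not isolated)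
Conditions: 11 (2.2 equiv), n-BuLi (4.4 equiv), THF, -78 to 0 °C; add 7, -78 °C to rt; H2O (excess 11 recovered)
Reagents that add atoms: none
Why: The weakly basic lithium acetylide adds 1,2 to the hindered cyclopentanone from the α face, anti to the angular methyl as in 17-keto steroids, giving the 8β-carbinol whose configuration is erased later, and the extra equivalent covers the free 3-OH.

Step 7
Reactants: 13 (1S,3aS,5S,7aS)-1-[(4S)-6-hydroxy-4-methylhex-1-yn-1-yl]-4,4,7a-trimethyloctahydro-1H-indene-1,5-diol
Product: 14 (S)-6-[(1S,3aS,5S,7aS)-5-acetoxy-1-hydroxy-4,4,7a-trimethyloctahydro-1H-inden-1-yl]-3-methylhex-5-yn-1-yl acetate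
Conditions: Ac2O (2.4 equiv), pyridine, DMAP (cat.), CH2Cl2, 0 °C to rt
Reagents that add atoms: acetic anhydride, CC(=O)OC(C)=O
Why: Chemoselective acylation takes the primary and the equatorial secondary OH but not the tertiary propargylic OH next to quaternary C10, so both target acetates are installed and the C15-OH is removed as a competing nucleophile for the next step.

Step 8
Reactants: 14 (S)-6-[(1S,3aS,5S,7aS)-5-acetoxy-1-hydroxy-4,4,7a-trimethyloctahydro-1H-inden-1-yl]-3-methylhex-5-yn-1-yl acetate
Product: 15 (13R,Z)-11-iodo-8-oxo-17-norlabd-9(11)-ene-3β,15-diyl diacetate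
Conditions: NIS (1.2 equiv), AgNTf2 (10 mol %), 4 Å MS, CH2Cl2/HFIP 9:1, -20 °C to rt, dark
Reagents that add atoms: N-iodosuccinimide, O=C1CCC(=O)N1I
Why: Proposed new method: Ag-activated NIS in a dry, ionising, non-nucleophilic medium forms an iodirenium ion on the dialkyl alkyne, and because the alkyne is linear there is no rotamer bias at C9, so the electron-richer C8-C10 σ-bond (quaternary migrating carbon, relief of vicinal C8/C10 crowding and of trans-hydrindane strain, C=O formation as driving force) shifts onto C9 anti to iodine with retention at C10, closing ring B as the (Z)-β-iodo enone while succinimide takes the carbinol proton; the closest known reaction types are the halonium-induced semipinacol enlargement of 1-(haloethynyl)cyclopentanols and the gold(I)-catalysed ring expansion of 1-alkynylcyclobutanols, neither shown for an unstrained carbinol with a dialkyl alkyne and a quaternary migrating centre.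

Step 9
Reactants: 15 (13R,Z)-11-iodo-8-oxo-17-norlabd-9(11)-ene-3β,15-diyl diacetate
Product: 17 (13S)-8-oxo-17-norlabdane-3β,15-diyl diacetate, via deiodinated E-enone 16 (not isolated)
Conditions: H2 (1 atm), 10 % Pd/C, NaOAc, EtOH, rt
Reagents that add atoms: none
Why: Catalytic hydrogenolysis of the vinyl C-I bond and hydrogenation of the strained exocyclic enone take place from the α face, opposite the axial C10 methyl, and this sets 9α-H with the side chain equatorial, which is also the thermodynamic epimer α to the ketone.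

Step 10
Reactants: 17 (13S)-8-oxo-17-norlabdane-3β,15-diyl diacetate
Product: 19 (13S)-8-(trifluoromethylsulfonyloxy)-17-norlabd-7-ene-3β,15-diyl diacetate, via potassium C7-enolate 18 (not isolated)
Conditions: KHMDS (1.05 equiv), THF, -78 °C; PhNTf2, -78 to 0 °C
Reagents that add atoms: N-phenylbis(trifluoromethanesulfonimide), O=S(=O)(N(c1ccccc1)S(=O)(=O)C(F)(F)F)C(F)(F)F
Why: Kinetic deprotonation of the 2-substituted cyclohexanone occurs at the unhindered C7-H rather than at the tertiary C9-H next to C10, the ketone is clearly more acidic than the acetates toward a silazide, and O-triflation locks the Δ7 regiochemistry without touching C9.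

Step 11
Reactants: 19 (13S)-8-(trifluoromethylsulfonyloxy)-17-norlabd-7-ene-3β,15-diyl diacetate
Product: 20 (3S,5R,9S,10R,13S)-labd-7-ene-3,15-diyl diacetate
Conditions: MeZnCl (2 equiv), Pd(PPh3)4 (5 mol %), LiCl, THF, 50 °C
Reagents that add atoms: methylzinc chloride, C[Zn]Cl
Why: Negishi cross-coupling replaces the triflate by the C17 methyl with the double bond held at C7-C8, the organozinc leaves both acetates intact, and no stereocentre is involved.

## Compound list
1 | 2-methylcyclopent-2-en-1-one | CC1=CCCC1=O | starting material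
2 | isopropenylmagnesium bromide | CC(=C)[Mg]Br | starting material
3 | allyl bromide | C=CCBr | starting material
4 | bromomagnesium (3S)-2-methyl-3-(prop-1-en-2-yl)cyclopent-1-en-1-olate | CC1=C(O[Mg]Br)CC[C@H]1C(C)=C | intermediate
5 | (2S,3S)-2-allyl-2-methyl-3-(prop-1-en-2-yl)cyclopentan-1-one (allyl trans to isopropenyl) | C=CC[C@]1(C)C(=O)CC[C@H]1C(C)=C | intermediate
6 | 3-[(1S,5S)-1-methyl-2-oxo-5-(prop-1-en-2-yl)cyclopentyl]propanal | O=CCC[C@]1(C)C(=O)CC[C@H]1C(C)=C | intermediate
7 | (3aS,5S,7aS)-5-hydroxy-4,4,7a-trimethyloctahydro-1H-inden-1-one (trans-fused, equatorial OH = 3β) | O=C1CC[C@H]2C(C)(C)[C@@H](O)CC[C@]12C | intermediate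
8 | 4-methyl-5,6-dihydro-2H-pyran-2-one | CC1=CC(=O)OCC1 | starting material
9 | (R)-4-methyltetrahydro-2H-pyran-2-one | O=C1C[C@H](C)CCO1 | intermediate
10 | (4R)-4-methyltetrahydro-2H-pyran-2-ol (lactol, anomers) | OC1C[C@H](C)CCO1 | intermediate
11 | (S)-3-methylhex-5-yn-1-ol | C#CC[C@H](C)CCO | intermediate
12 | dilithium salt of 11 (acetylide alkoxide) | [Li]C#CC[C@H](C)CCO[Li] | intermediate
13 | (1S,3aS,5S,7aS)-1-[(4S)-6-hydroxy-4-methylhex-1-yn-1-yl]-4,4,7a-trimethyloctahydro-1H-indene-1,5-diol | OCC[C@@H](C)CC#C[C@]1(O)CC[C@H]2C(C)(C)[C@@H](O)CC[C@]12C | intermediate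
14 | 3,15-di-O-acetate of 13 (tertiary 8β-OH free) | CC(=O)OCC[C@@H](C)CC#C[C@]1(O)CC[C@H]2C(C)(C)[C@@H](OC(C)=O)CC[C@]12C | intermediate
15 | (13R,Z)-11-iodo-8-oxo-17-norlabd-9(11)-ene-3β,15-diyl diacetate (trans-decalin) | CC(=O)OCC[C@@H](C)C/C(I)=C1/C(=O)CC[C@H]2C(C)(C)[C@@H](OC(C)=O)CC[C@]12C | intermediate
16 | (13S,E)-8-oxo-17-norlabd-9(11)-ene-3β,15-diyl diacetate | CC(=O)OCC[C@@H](C)C/C=C1/C(=O)CC[C@H]2C(C)(C)[C@@H](OC(C)=O)CC[C@]12C | intermediate
17 | (13S)-8-oxo-17-norlabdane-3β,15-diyl diacetate (5α-H, 9α-H, 10β-Me) | CC(=O)OCC[C@@H](C)CC[C@H]1C(=O)CC[C@H]2C(C)(C)[C@@H](OC(C)=O)CC[C@]12C | intermediate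
18 | potassium Δ7-enolate of 17 | CC(=O)OCC[C@@H](C)CC[C@H]1C([O-])=CC[C@H]2C(C)(C)[C@@H](OC(C)=O)CC[C@]12C.[K+] | intermediate
19 | (13S)-8-(trifluoromethylsulfonyloxy)-17-norlabd-7-ene-3β,15-diyl diacetate | CC(=O)OCC[C@@H](C)CC[C@H]1C(OS(=O)(=O)C(F)(F)F)=CC[C@H]2C(C)(C)[C@@H](OC(C)=O)CC[C@]12C | intermediate
20 | (3S,5R,9S,10R,13S)-labd-7-ene-3,15-diyl diacetate (CNP0251773.1) | CC(=O)OCC[C@@H](C)CC[C@H]1C(C)=CC[C@H]2C(C)(C)[C@@H](OC(C)=O)CC[C@]12C | target

## Step count and risks
Total step count: 11. Longest linear sequence: 9 (steps 1, 2, 3, 6, 7, 8, 9, 10, 11).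

**Step 8 (the new ring expansion).**
- The risks are migration of C7 instead of C10, fragmentation to ketone plus iodoalkyne, and an iodo-Meyer-Schuster pathway if water is present.
- The fallback uses known chemistry, sets out from 14 and comes back at 17.
- CO2-assisted silver-catalysed hydration of the propargylic alcohol places the carbonyl on C9 and gives the α-hydroxy ketone F1.
- KOH in MeOH then triggers the base-mediated α-ketol (acyloin) ring enlargement. This is the reaction used for D-homoannulation of 17α-hydroxy-20-keto steroids, where the quaternary carbon migrates. Both acetates are lost here, and the product is the ring-enlarged 9-hydroxy-8-ketone F2.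
- SmI2 in THF/HMPA removes the tertiary α-hydroxyl and, after protonation to the equatorial epimer, gives the keto diol F3.
- Ac2O/pyridine converts this into 17.

**Step 1 (ACA with an sp2 Grignard).**
- The risks are low ee and competing 1,2-addition.
- The fallback sets out from 1 and comes back at 5.
- Rh(I)/BINAP/Et3N-catalysed 1,4-addition of potassium isopropenyltrifluoroborate in aqueous toluene gives the 2-methyl-3-isopropenyl ketone F4. Its C2 epimers are irrelevant.
- Thermodynamic silylation (TMSCl, NaI, Et3N, MeCN) gives the tetrasubstituted silyl enol ether F5.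
- Fluoride-promoted allylation with 3 occurs anti to the isopropenyl group and gives 5.

**Step 3 (MHAT closure onto the aldehyde).**
- The risks are premature reduction of the C4 radical, reversible C-O radical formation, and a poor ratio of C3 epimers.
- The fallback sets out from 6 and comes back at 7.
- I2 with aqueous NH3 converts the aldehyde into the keto nitrile F6.
- The same Fe-H conditions close the C4 radical onto the nitrile to give the ketimine F7, which is hydrolysed on work-up to the 3,8-dione F8.
- NaBH4 at low temperature reduces the six-ring ketone by axial attack to the 3β-alcohol 7. The cyclopentanone next to the quaternary carbon reacts more slowly.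

## Further compounds
F1 | step 8 | (S)-6-[(1S,3aS,5S,7aS)-5-acetoxy-1-hydroxy-4,4,7a-trimethyloctahydro-1H-inden-1-yl]-3-methyl-6-oxohexyl acetate | CC(=O)OCC[C@@H](C)CCC(=O)[C@]1(O)CC[C@H]2C(C)(C)[C@@H](OC(C)=O)CC[C@]12C
F2 | step 8 | (13S)-3β,9,15-trihydroxy-17-norlabdan-8-one (C9 configuration irrelevant) | OCC[C@@H](C)CCC1(O)C(=O)CC[C@H]2C(C)(C)[C@@H](O)CC[C@]12C
F3 | step 8 | (13S)-3β,15-dihydroxy-17-norlabdan-8-one | OCC[C@@H](C)CC[C@H]1C(=O)CC[C@H]2C(C)(C)[C@@H](O)CC[C@]12C
F4 | step 1 | (3R)-2-methyl-3-(prop-1-en-2-yl)cyclopentan-1-one (C2 epimers) | CC1C(=O)CC[C@H]1C(C)=C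
F5 | step 1 | (S)-trimethyl{[2-methyl-3-(prop-1-en-2-yl)cyclopent-1-en-1-yl]oxy}silane | C=C(C)[C@@H]1CCC(O[Si](C)(C)C)=C1C
F6 | step 3 | 3-[(1S,5S)-1-methyl-2-oxo-5-(prop-1-en-2-yl)cyclopentyl]propanenitrile | N#CCC[C@]1(C)C(=O)CC[C@H]1C(C)=C
F7 | step 3 | (3aS,7aS)-5-imino-4,4,7a-trimethyloctahydro-1H-inden-1-one | O=C1CC[C@H]2C(C)(C)C(=N)CC[C@]12C
F8 | step 3 | (3aS,7aS)-4,4,7a-trimethylhexahydro-1H-indene-1,5(4H)-dione | O=C1CC[C@H]2C(C)(C)C(=O)CC[C@]12C
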